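**Plan**

1. Retrosynthesis: the 22-membered lactone ring is opened first at C13–C14 (sp3–sp2), then at the ester bond C1(=O)–O–C21. The acid half C1–C13 is cut at C8–C9 and C6–C7; the alcohol half C14–C30 at C16–C17, C18=C19, C20–C21 and C23–C24.
2. Forward: alkene C1–C8 and alkyne C9–C13 are joined by a ruthenium-catalysed alkene–alkyne coupling that also creates the C9 methylidene and the (E)-C6=C7 bond. The alcohol half grows from a stannylacrolein by crotylboration, cross-metathesis, Stille coupling and propargylation. Esterification joins the halves, and the only ring, the macrolactone, is closed last at C13–C14.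
3. Enabling feature: in the ring, C14=C15 is an isolated trans CH=CH between two methylenes (C13, C16), and C13 is an unbranched primary carbon. The C17 carbinol can therefore carry a propargyl group (C16–C15≡C14) and C13 a primary triflate. One copper hydride event (anti-Markovnikov hydrocupration of the terminal alkyne, then alkylation of the alkenylcopper) forms C13–C14, the (E)-alkene and the ring together.
4. Stereochemistry: C5 is bought (chloro-hydroxy-keto ester 1) and relayed to C3 by a 1,3-anti reduction. C11 and C17 come from BINOL–titanium propargylations, C20/C21 from a phosphoric-acid-catalysed (E)-crotylboration. Alkene geometry comes from the Alder-ene coupling (6E), metathesis (18E), hydrostannation (22E), Red-Al/iodine (24Z), Wittig (26Z) and syn-hydrocupration (14E).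

Key step: step 24

Remark: locants C1–C30 in the text follow the target chain (C1 lactone carbonyl, C21 the O-bearing ring carbon, C22–C30 the side chain); compound names carry their own locants. TBS = tert-butyldimethylsilyl, TES = triethylsilyl, SIPr = 1,3-bis(2,6-diisopropylphenyl)imidazolidin-2-ylidene, TRIP = 3,3'-bis(2,4,6-triisopropylphenyl)-1,1'-binaphthyl-2,2'-diyl hydrogen phosphate.

**Acid half (C1–C13)**

Step 1
Reactants: 1 tert-butyl (5S)-6-chloro-5-hydroxy-3-oxohexanoate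
Product: 2 tert-butyl (3S,5S)-6-chloro-3,5-dihydroxyhexanoate
Conditions: Me4NBH(OAc)3, MeCN/AcOH, −30 °C
Reagents that add atoms: none
Why: Evans–Saksena reduction: the C5 hydroxyl binds boron and delivers hydride to the C3 ketone through a chair transition state, so the new C3 centre is set 1,3-anti to C5 by substrate control.

Step 2
Reactants: 2 tert-butyl (3S,5S)-6-chloro-3,5-dihydroxyhexanoate
Product: 3 tert-butyl (3S)-3-hydroxy-4-[(2S)-oxiran-2-yl]butanoate
Conditions: K2CO3, MeOH, 0 °C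
Reagents that add atoms: none
Why: Intramolecular Williamson etherification of the chlorohydrin (3-exo-tet attack of the C5 alkoxide on C6), which leaves both stereocentres untouched and should be faster than five-membered ether formation from the C3 hydroxyl.

Step 3
Reactants: 3 tert-butyl (3S)-3-hydroxy-4-[(2S)-oxiran-2-yl]butanoate
Product: 4 tert-butyl (3S,5R)-3,5-dihydroxyoct-7-enoate
Conditions: CH2=CHMgBr (3 equiv), CuI (10 mol %), THF, −40 to −20 °C
Reagents that add atoms: vinylmagnesium bromide, `C=C[Mg]Br`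
Why: Copper-catalysed Grignard opening of a terminal epoxide at its unsubstituted carbon (C6) installs the allyl group without touching C5 (the descriptor changes by priority only), the tert-butyl ester being inert at this temperature.

Step 4
Reactants: 4 tert-butyl (3S,5R)-3,5-dihydroxyoct-7-enoate
Product: 5 tert-butyl (3S,5R)-3,5-bis(TBS-oxy)oct-7-enoate
Conditions: TBSCl, imidazole, DMF, 35 °C
Reagents that add atoms: tert-butyldimethylsilyl chloride, `CC(C)(C)[Si](C)(C)Cl`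
Why: Imidazole-promoted silylation of both secondary alcohols under conditions that do not affect the tert-butyl ester or the stereocentres.

Step 5
Reactants: 6 3-(TBS-oxy)propanal
Product: 7 (3R)-1-(TBS-oxy)hex-5-yn-3-ol
Conditions: allenylSnBu3, (R)-BINOL (20 mol %), Ti(OiPr)4 (10 mol %), 4 Å MS, CH2Cl2, −20 °C
Reagents that add atoms: allenyltributylstannane, `C=C=C[Sn](CCCC)(CCCC)CCCC`
Why: Keck-type asymmetric propargylation: the BINOL–titanium Lewis acid activates the aldehyde and the allenylstannane adds through its γ-carbon (SE2'), the (R)-BINOL complex exposing the Re face as in the parent allylation, which sets the C11 carbinol.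

Step 6
Reactants: 7 (3R)-1-(TBS-oxy)hex-5-yn-3-ol
Product: 8 (3R)-1,3-bis(TBS-oxy)hex-5-yne
Conditions: TBSCl, imidazole, DMF, rt
Reagents that add atoms: tert-butyldimethylsilyl chloride, `CC(C)(C)[Si](C)(C)Cl`
Why: Standard imidazole-promoted silylation of the secondary alcohol with no effect on the stereocentre or the alkyne.

Step 7
Reactants: 5 tert-butyl (3S,5R)-3,5-bis(TBS-oxy)oct-7-enoate; 8 (3R)-1,3-bis(TBS-oxy)hex-5-yne
Product: 9 tert-butyl (3S,5S,6E,11R)-3,5,11,13-tetrakis(TBS-oxy)-9-methylidenetridec-6-enoate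
Conditions: [CpRu(MeCN)3]PF6 (10 mol %), acetone, rt
Reagents that add atoms: none
Why: Ruthenium-catalysed alkene–alkyne coupling of Alder-ene type: oxidative cyclisation to a ruthenacyclopentene joins C8 to the internal alkyne carbon C9, and β-hydride elimination of a C6–H followed by reductive elimination gives the branched 1,4-diene with the C9 methylidene and the (E)-C6=C7 bond, no stereocentre being involved.

Step 8
Reactants: 9 tert-butyl (3S,5S,6E,11R)-3,5,11,13-tetrakis(TBS-oxy)-9-methylidenetridec-6-enoate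
Product: 11 (3S,5S,6E,11R)-3,5,11,13-tetrakis(TBS-oxy)-9-methylidenetridec-6-enoic acid, via trimethylsilyl ester 10 (not isolated)
Conditions: TMSOTf, 2,6-lutidine, CH2Cl2, 0 °C; then pH 7 buffer
Reagents that add atoms: none
Why: Silyl-triflate-mediated tert-butyl ester cleavage: O-silylation of the ester releases isobutene to give the silyl ester, which hydrolyses on work-up, while the buffered conditions should spare the TBS ethers and the skipped diene.

**Side-chain iodide (C24–C30)**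

Step 9
Reactants: 12 but-2-yn-1-ol
Product: 14 (2Z)-3-iodobut-2-en-1-ol, via alkenylalanate 13 (not isolated)
Conditions: NaAlH2(OCH2CH2OMe)2 (Red-Al), THF, 0 °C to rt; EtOAc; then I2, −78 °C
Reagents that add atoms: iodine, `II`
Why: Hydroxyl-directed trans-hydroalumination of the propargylic alcohol puts aluminium on C3 and hydride on C2, and iododealumination with retention gives the (Z)-iodoalkene that becomes the 24Z bond.

Step 10
Reactants: 14 (2Z)-3-iodobut-2-en-1-ol
Product: 15 (2Z)-3-iodobut-2-enal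
Conditions: MnO2, CH2Cl2, rt
Reagents that add atoms: none
Why: Allylic alcohol oxidation on MnO2 under neutral conditions, which should keep the Z geometry of the sensitive β-iodoenal (used without storage).

Step 11
Reactants: 15 (2Z)-3-iodobut-2-enal
Product: 16 (2Z,4Z)-2-iodoocta-2,4,7-triene
Conditions: Ph3P+CH2CH2CH=CH2 Br−, NaN(SiMe3)2, THF, −78 °C; then 15, −78 to 0 °C
Reagents that add atoms: but-3-en-1-yltriphenylphosphonium bromide, `C=CCC[P+](c1ccccc1)(c1ccccc1)c1ccccc1.[Br-]`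
Why: Wittig olefination with a non-stabilised ylide under lithium-free conditions, whose kinetically controlled oxaphosphetane formation gives the (Z)-alkene (the future 26Z bond) and leaves the iodoalkene geometry intact.

**Alcohol half (C14–C30)**

Step 12
Reactants: 17 prop-2-yn-1-ol
Product: 18 (2E)-3-(tributylstannyl)prop-2-en-1-ol
Conditions: Bu3SnH, AIBN (cat.), 80 °C
Reagents that add atoms: tributyltin hydride, `CCCC[SnH](CCCC)CCCC`
Why: Radical hydrostannation of the terminal alkyne: the stannyl radical adds to the terminal carbon and reversible addition equilibrates the product to the (E)-alkenylstannane, which is separated from minor isomers.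

Step 13
Reactants: 18 (2E)-3-(tributylstannyl)prop-2-en-1-ol
Product: 19 (2E)-3-(tributylstannyl)prop-2-enal
Conditions: MnO2, CH2Cl2, rt
Reagents that add atoms: none
Why: Neutral MnO2 oxidation of the allylic alcohol, compatible with the acid-sensitive alkenylstannane and retaining the E geometry.

Step 14
Reactants: 19 (2E)-3-(tributylstannyl)prop-2-enal
Product: 20 (1E,3R,4R)-4-methyl-1-(tributylstannyl)hexa-1,5-dien-3-ol
Conditions: (E)-crotyl-B(pin), (R)-TRIP (5 mol %), 4 Å MS, toluene, −30 °C; aqueous work-up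
Reagents that add atoms: (E)-crotylboronic acid pinacol ester, `C/C=C/CB1OC(C)(C)C(C)(C)O1`
Why: Chiral-phosphoric-acid-catalysed crotylboration: the closed chair transition state translates the (E)-crotyl geometry into the anti C20/C21 relationship, and the (R)-acid, hydrogen-bonded to the boronate oxygen and the formyl hydrogen, directs addition to the Re face of the enal, which sets both centres.

Step 15
Reactants: 20 (1E,3R,4R)-4-methyl-1-(tributylstannyl)hexa-1,5-dien-3-ol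
Product: 21 triethyl{[(1E,3R,4R)-4-methyl-1-(tributylstannyl)hexa-1,5-dien-3-yl]oxy}silane
Conditions: TESCl, imidazole, CH2Cl2, 0 °C
Reagents that add atoms: chlorotriethylsilane, `CC[Si](Cl)(CC)CC`
Why: Silylation gives a temporary C21 protecting group that can later be removed in the presence of TBS ethers.

Step 16
Reactants: 21 triethyl{[(1E,3R,4R)-4-methyl-1-(tributylstannyl)hexa-1,5-dien-3-yl]oxy}silane
Product: 22 (2E,4R,5R,6E)-4-methyl-5-(TES-oxy)-7-(tributylstannyl)hepta-2,6-dienal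
Conditions: crotonaldehyde (5 equiv), second-generation Hoveyda–Grubbs catalyst [RuCl2(H2IMes)(=CH–C6H4-2-OiPr)] (5 mol %), CH2Cl2, 40 °C
Reagents that add atoms: (E)-crotonaldehyde, `C/C=C/C=O`
Why: Olefin cross-metathesis of the monosubstituted alkene with an electron-poor partner should give the (E)-enal under thermodynamic control, the 1,2-disubstituted alkenylstannane being too hindered to enter the cycle.

Step 17
Reactants: 22 (2E,4R,5R,6E)-4-methyl-5-(TES-oxy)-7-(tributylstannyl)hepta-2,6-dienal; 16 (2Z,4Z)-2-iodoocta-2,4,7-triene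
Product: 23 (2E,4R,5S,6E,8Z,10Z)-4,8-dimethyl-5-(TES-oxy)tetradeca-2,6,8,10,13-pentaenal
Conditions: Pd2(dba)3 (5 mol %), AsPh3 (20 mol %), NMP, rt
Reagents that add atoms: none
Why: Stille coupling (oxidative addition of the alkenyl iodide to zerovalent palladium, tin-to-palladium transmetalation, reductive elimination) forms C23–C24 with retention of both alkene geometries and tolerates the enal.

Step 18
Reactants: 23 (2E,4R,5S,6E,8Z,10Z)-4,8-dimethyl-5-(TES-oxy)tetradeca-2,6,8,10,13-pentaenal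
Product: 24 (4S,5E,7R,8S,9E,11Z,13Z)-7,11-dimethyl-8-(TES-oxy)heptadeca-5,9,11,13,16-pentaen-1-yn-4-ol
Conditions: allenylSnBu3, (S)-BINOL (20 mol %), Ti(OiPr)4 (10 mol %), 4 Å MS, CH2Cl2, −20 °C
Reagents that add atoms: allenyltributylstannane, `C=C=C[Sn](CCCC)(CCCC)CCCC`
Why: Keck-type asymmetric propargylation under catalyst control: the (S)-BINOL–titanium complex directs the allenylstannane to the Si face of the enal carbonyl in a 1,2-addition, setting C17 independently of the remote C20/C21 centres.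

Step 19
Reactants: 24 (4S,5E,7R,8S,9E,11Z,13Z)-7,11-dimethyl-8-(TES-oxy)heptadeca-5,9,11,13,16-pentaen-1-yn-4-ol
Product: 25 (4S,5E,7R,8S,9E,11Z,13Z)-4-(TBS-oxy)-7,11-dimethyl-8-(TES-oxy)heptadeca-5,9,11,13,16-pentaen-1-yne
Conditions: TBSCl, imidazole, DMF, rt
Reagents that add atoms: tert-butyldimethylsilyl chloride, `CC(C)(C)[Si](C)(C)Cl`
Why: Standard silylation of the C17 alcohol under mildly basic conditions that the polyene, the alkyne and the TES ether tolerate.

Step 20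
Reactants: 25 (4S,5E,7R,8S,9E,11Z,13Z)-4-(TBS-oxy)-7,11-dimethyl-8-(TES-oxy)heptadeca-5,9,11,13,16-pentaen-1-yne
Product: 26 (4S,5E,7R,8S,9E,11Z,13Z)-4-(TBS-oxy)-7,11-dimethylheptadeca-5,9,11,13,16-pentaen-1-yn-8-ol
Conditions: HF·pyridine, pyridine, THF, 0 °C
Reagents that add atoms: none
Why: Buffered fluoride cleavage distinguishes the more labile triethylsilyl ether from the TBS ether, freeing only the C21 hydroxyl without ionising the trienyl carbinol.

**Union and ring closure**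

Step 21
Reactants: 11 (3S,5S,6E,11R)-3,5,11,13-tetrakis(TBS-oxy)-9-methylidenetridec-6-enoic acid; 26 (4S,5E,7R,8S,9E,11Z,13Z)-4-(TBS-oxy)-7,11-dimethylheptadeca-5,9,11,13,16-pentaen-1-yn-8-ol
Product: 28 (4S,5E,7R,8S,9E,11Z,13Z)-4-(TBS-oxy)-7,11-dimethylheptadeca-5,9,11,13,16-pentaen-1-yn-8-yl (3S,5S,6E,11R)-3,5,11,13-tetrakis(TBS-oxy)-9-methylidenetridec-6-enoate, via mixed anhydride 27 (not isolated)
Conditions: 2,4,6-trichlorobenzoyl chloride, Et3N, toluene, rt; then 26, DMAP, rt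
Reagents that add atoms: none
Why: Yamaguchi esterification: DMAP attacks the mixed anhydride at the aliphatic carbonyl and the acylpyridinium acylates the C21 hydroxyl at oxygen, so C21 keeps its configuration.

Step 22
Reactants: 28 seco ester (five TBS ethers, see list)
Product: 29 (4S,5E,7R,8S,9E,11Z,13Z)-4-(TBS-oxy)-7,11-dimethylheptadeca-5,9,11,13,16-pentaen-1-yn-8-yl (3S,5S,6E,11R)-3,5,11-tris(TBS-oxy)-13-hydroxy-9-methylidenetridec-6-enoate
Conditions: HF·pyridine, pyridine, THF, 0 °C to rt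
Reagents that add atoms: none
Why: Sterically controlled desilylation: the primary C13 TBS ether should be cleaved much faster than the four secondary TBS ethers under buffered HF·pyridine.

Step 23
Reactants: 29 primary alcohol (see list)
Product: 30 (4S,5E,7R,8S,9E,11Z,13Z)-4-(TBS-oxy)-7,11-dimethylheptadeca-5,9,11,13,16-pentaen-1-yn-8-yl (3S,5S,6E,11R)-3,5,11-tris(TBS-oxy)-9-methylidene-13-[(trifluoromethanesulfonyl)oxy]tridec-6-enoate
Conditions: Tf2O, 2,6-lutidine, CH2Cl2, −78 °C; rapid filtration through silica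
Reagents that add atoms: trifluoromethanesulfonic anhydride, `O=S(=O)(OS(=O)(=O)C(F)(F)F)C(F)(F)F`
Why: O-Sulfonylation of the primary alcohol at low temperature with a hindered base gives the primary alkyl triflate, which is used at once.

Step 24
Reactants: 30 alkynyl triflate (see list)
Product: 32 (3S,5S,6E,11S,14E,17S,18E,20R,21S,22E,24Z,26Z)-3,5,11,17-tetrakis(TBS-oxy)-20,24-dimethyl-9-methylidenetriaconta-6,14,18,22,24,26,29-heptaen-21-olide, via alkenylcopper 31 (not isolated)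
Conditions: (SIPr)CuOTf (20 mol %), (Me2HSi)2O, CsF, 1,4-dioxane (2 mM), 45 °C
Reagents that add atoms: none
Why: Proposed new method: the copper hydride formed from (SIPr)CuOTf, CsF and the silane adds syn and anti-Markovnikov across the terminal C14≡C15 alkyne (Cu on C14, H on C15) to give the (E)-alkenylcopper 31, whose C14 then displaces the primary C13 triflate in a polar substitution that forms the C13–C14 bond and returns (SIPr)CuOTf for conversion back to the hydride. The closest known reaction type is the intermolecular copper-hydride-catalysed anti-Markovnikov hydroalkylation of terminal alkynes with primary alkyl triflates, which gives (E)-alkenes; the new element is its intramolecular use to close a large ring. The 22-membered lactone ring closes in a 22-exo-tet mode (the C13–O bond of the leaving group lies outside the new ring), and the 2 mM concentration should favour it over oligomerisation. No stereocentre is formed; the one new stereo-element, the (E)-C14=C15 alkene, is fixed by the syn hydrocupration followed by substitution with retention at the alkenyl carbon. The step needs chemoselectivity for the single terminal alkyne over the isolated alkenes, the triene and the ester, which rests on the bulky (SIPr)CuH inserting terminal alkynes far faster than unactivated, 1,1-disubstituted or internal alkenes and on the alkenylcopper having no β-leaving group (the C17 silyl ether is γ). Because the alkylation is polar, no C13 radical arises that could cyclise onto the C9 methylidene, which is why this closure is preferred to a radical decarboxylative coupling at the same bond.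

Step 25
Reactants: 32 tetra-TBS macrolactone (see list)
Product: 33 (3S,5S,6E,11S,14E,17S,18E,20R,21S,22E,24Z,26Z)-3,5,11,17-tetrahydroxy-20,24-dimethyl-9-methylidenetriaconta-6,14,18,22,24,26,29-heptaen-21-olide (CNP0297533.1)
Conditions: HF·pyridine, pyridine, THF, 0 °C to rt
Reagents that add atoms: none
Why: Global desilylation with buffered HF·pyridine removes the four TBS groups without the basic conditions that could cause translactonisation or β-elimination of the β-hydroxy lactone.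

**Compound list**

1 | tert-butyl (5S)-6-chloro-5-hydroxy-3-oxohexanoate | `CC(C)(C)OC(=O)CC(=O)C[C@H](O)CCl` | starting material
2 | tert-butyl (3S,5S)-6-chloro-3,5-dihydroxyhexanoate | `CC(C)(C)OC(=O)C[C@@H](O)C[C@H](O)CCl` | intermediate
3 | tert-butyl (3S)-3-hydroxy-4-[(2S)-oxiran-2-yl]butanoate | `CC(C)(C)OC(=O)C[C@@H](O)C[C@H]1CO1` | intermediate
4 | tert-butyl (3S,5R)-3,5-dihydroxyoct-7-enoate | `CC(C)(C)OC(=O)C[C@@H](O)C[C@H](O)CC=C` | intermediate
5 | tert-butyl (3S,5R)-3,5-bis(TBS-oxy)oct-7-enoate | `CC(C)(C)OC(=O)C[C@@H](O[Si](C)(C)C(C)(C)C)C[C@H](O[Si](C)(C)C(C)(C)C)CC=C` | intermediate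
6 | 3-(TBS-oxy)propanal | `O=CCCO[Si](C)(C)C(C)(C)C` | starting material
7 | (3R)-1-(TBS-oxy)hex-5-yn-3-ol | `C#CC[C@@H](O)CCO[Si](C)(C)C(C)(C)C` | intermediate
8 | (3R)-1,3-bis(TBS-oxy)hex-5-yne | `C#CC[C@@H](O[Si](C)(C)C(C)(C)C)CCO[Si](C)(C)C(C)(C)C` | intermediate
9 | tert-butyl (3S,5S,6E,11R)-3,5,11,13-tetrakis(TBS-oxy)-9-methylidenetridec-6-enoate | `CC(C)(C)OC(=O)C[C@@H](O[Si](C)(C)C(C)(C)C)C[C@H](O[Si](C)(C)C(C)(C)C)/C=C/CC(=C)C[C@@H](O[Si](C)(C)C(C)(C)C)CCO[Si](C)(C)C(C)(C)C` | intermediate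
10 | trimethylsilyl (3S,5S,6E,11R)-3,5,11,13-tetrakis(TBS-oxy)-9-methylidenetridec-6-enoate | `C[Si](C)(C)OC(=O)C[C@@H](O[Si](C)(C)C(C)(C)C)C[C@H](O[Si](C)(C)C(C)(C)C)/C=C/CC(=C)C[C@@H](O[Si](C)(C)C(C)(C)C)CCO[Si](C)(C)C(C)(C)C` | intermediate
11 | (3S,5S,6E,11R)-3,5,11,13-tetrakis(TBS-oxy)-9-methylidenetridec-6-enoic acid | `OC(=O)C[C@@H](O[Si](C)(C)C(C)(C)C)C[C@H](O[Si](C)(C)C(C)(C)C)/C=C/CC(=C)C[C@@H](O[Si](C)(C)C(C)(C)C)CCO[Si](C)(C)C(C)(C)C` | intermediate
12 | but-2-yn-1-ol | `CC#CCO` | starting material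
13 | sodium 2,2-bis(2-methoxyethoxy)-3-methyl-2,5-dihydro-1,2-oxaluminol-2-uide (cyclic (Z)-alkenylalanate, Al on C3 and on O) | `CC1=CCO[Al-]1(OCCOC)OCCOC.[Na+]` | intermediate
14 | (2Z)-3-iodobut-2-en-1-ol | `C/C(I)=C/CO` | intermediate
15 | (2Z)-3-iodobut-2-enal | `C/C(I)=C/C=O` | intermediate
16 | (2Z,4Z)-2-iodoocta-2,4,7-triene | `C=CC\C=C/C=C(C)\I` | intermediate
17 | prop-2-yn-1-ol | `C#CCO` | starting material
18 | (2E)-3-(tributylstannyl)prop-2-en-1-ol | `OC/C=C/[Sn](CCCC)(CCCC)CCCC` | intermediate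
19 | (2E)-3-(tributylstannyl)prop-2-enal | `O=C/C=C/[Sn](CCCC)(CCCC)CCCC` | intermediate
20 | (1E,3R,4R)-4-methyl-1-(tributylstannyl)hexa-1,5-dien-3-ol | `C=C[C@@H](C)[C@@H](O)/C=C/[Sn](CCCC)(CCCC)CCCC` | intermediate
21 | triethyl{[(1E,3R,4R)-4-methyl-1-(tributylstannyl)hexa-1,5-dien-3-yl]oxy}silane | `C=C[C@@H](C)[C@@H](O[Si](CC)(CC)CC)/C=C/[Sn](CCCC)(CCCC)CCCC` | intermediate
22 | (2E,4R,5R,6E)-4-methyl-5-(TES-oxy)-7-(tributylstannyl)hepta-2,6-dienal | `O=C/C=C/[C@@H](C)[C@@H](O[Si](CC)(CC)CC)/C=C/[Sn](CCCC)(CCCC)CCCC` | intermediate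
23 | (2E,4R,5S,6E,8Z,10Z)-4,8-dimethyl-5-(TES-oxy)tetradeca-2,6,8,10,13-pentaenal | `C=CC\C=C/C=C(C)\C=C\[C@H](O[Si](CC)(CC)CC)[C@H](C)/C=C/C=O` | intermediate
24 | (4S,5E,7R,8S,9E,11Z,13Z)-7,11-dimethyl-8-(TES-oxy)heptadeca-5,9,11,13,16-pentaen-1-yn-4-ol | `C=CC\C=C/C=C(C)\C=C\[C@H](O[Si](CC)(CC)CC)[C@H](C)/C=C/[C@@H](O)CC#C` | intermediate
25 | (4S,5E,7R,8S,9E,11Z,13Z)-4-(TBS-oxy)-7,11-dimethyl-8-(TES-oxy)heptadeca-5,9,11,13,16-pentaen-1-yne | `C=CC\C=C/C=C(C)\C=C\[C@H](O[Si](CC)(CC)CC)[C@H](C)/C=C/[C@@H](O[Si](C)(C)C(C)(C)C)CC#C` | intermediate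
26 | (4S,5E,7R,8S,9E,11Z,13Z)-4-(TBS-oxy)-7,11-dimethylheptadeca-5,9,11,13,16-pentaen-1-yn-8-ol | `C=CC\C=C/C=C(C)\C=C\[C@H](O)[C@H](C)/C=C/[C@@H](O[Si](C)(C)C(C)(C)C)CC#C` | intermediate
27 | (3S,5S,6E,11R)-3,5,11,13-tetrakis(TBS-oxy)-9-methylidenetridec-6-enoic 2,4,6-trichlorobenzoic anhydride | `Clc1cc(Cl)cc(Cl)c1C(=O)OC(=O)C[C@@H](O[Si](C)(C)C(C)(C)C)C[C@H](O[Si](C)(C)C(C)(C)C)/C=C/CC(=C)C[C@@H](O[Si](C)(C)C(C)(C)C)CCO[Si](C)(C)C(C)(C)C` | intermediate
28 | (4S,5E,7R,8S,9E,11Z,13Z)-4-(TBS-oxy)-7,11-dimethylheptadeca-5,9,11,13,16-pentaen-1-yn-8-yl (3S,5S,6E,11R)-3,5,11,13-tetrakis(TBS-oxy)-9-methylidenetridec-6-enoate | `C=CC\C=C/C=C(C)\C=C\[C@H](OC(=O)C[C@@H](O[Si](C)(C)C(C)(C)C)C[C@H](O[Si](C)(C)C(C)(C)C)/C=C/CC(=C)C[C@@H](O[Si](C)(C)C(C)(C)C)CCO[Si](C)(C)C(C)(C)C)[C@H](C)/C=C/[C@@H](O[Si](C)(C)C(C)(C)C)CC#C` | intermediate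
29 | (4S,5E,7R,8S,9E,11Z,13Z)-4-(TBS-oxy)-7,11-dimethylheptadeca-5,9,11,13,16-pentaen-1-yn-8-yl (3S,5S,6E,11R)-3,5,11-tris(TBS-oxy)-13-hydroxy-9-methylidenetridec-6-enoate | `C=CC\C=C/C=C(C)\C=C\[C@H](OC(=O)C[C@@H](O[Si](C)(C)C(C)(C)C)C[C@H](O[Si](C)(C)C(C)(C)C)/C=C/CC(=C)C[C@@H](O[Si](C)(C)C(C)(C)C)CCO)[C@H](C)/C=C/[C@@H](O[Si](C)(C)C(C)(C)C)CC#C` | intermediate
30 | (4S,5E,7R,8S,9E,11Z,13Z)-4-(TBS-oxy)-7,11-dimethylheptadeca-5,9,11,13,16-pentaen-1-yn-8-yl (3S,5S,6E,11R)-3,5,11-tris(TBS-oxy)-9-methylidene-13-[(trifluoromethanesulfonyl)oxy]tridec-6-enoate | `C=CC\C=C/C=C(C)\C=C\[C@H](OC(=O)C[C@@H](O[Si](C)(C)C(C)(C)C)C[C@H](O[Si](C)(C)C(C)(C)C)/C=C/CC(=C)C[C@@H](O[Si](C)(C)C(C)(C)C)CCOS(=O)(=O)C(F)(F)F)[C@H](C)/C=C/[C@@H](O[Si](C)(C)C(C)(C)C)CC#C` | intermediate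
31 | (E)-alkenylcopper: triflate 30 in which the C14≡C15 alkyne has become (E)-C15H=C14H–Cu(SIPr), Cu on C14 | `C=CC\C=C/C=C(C)\C=C\[C@H](OC(=O)C[C@@H](O[Si](C)(C)C(C)(C)C)C[C@H](O[Si](C)(C)C(C)(C)C)/C=C/CC(=C)C[C@@H](O[Si](C)(C)C(C)(C)C)CCOS(=O)(=O)C(F)(F)F)[C@H](C)/C=C/[C@@H](O[Si](C)(C)C(C)(C)C)C/C=C/[Cu-]C1=[N+](c2c(C(C)C)cccc2C(C)C)CCN1c1c(C(C)C)cccc1C(C)C` | intermediate
32 | (3S,5S,6E,11S,14E,17S,18E,20R,21S,22E,24Z,26Z)-3,5,11,17-tetrakis(TBS-oxy)-20,24-dimethyl-9-methylidenetriaconta-6,14,18,22,24,26,29-heptaen-21-olide | `C=CC\C=C/C=C(C)\C=C\[C@@H]1OC(=O)C[C@@H](O[Si](C)(C)C(C)(C)C)C[C@H](O[Si](C)(C)C(C)(C)C)/C=C/CC(=C)C[C@@H](O[Si](C)(C)C(C)(C)C)CC/C=C/C[C@H](O[Si](C)(C)C(C)(C)C)/C=C/[C@H]1C` | intermediate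
33 | (3S,5S,6E,11S,14E,17S,18E,20R,21S,22E,24Z,26Z)-3,5,11,17-tetrahydroxy-20,24-dimethyl-9-methylidenetriaconta-6,14,18,22,24,26,29-heptaen-21-olide (CNP0297533.1) | `C=CC\C=C/C=C(C)\C=C\[C@@H]1OC(=O)C[C@@H](O)C[C@H](O)/C=C/CC(=C)C[C@@H](O)CC/C=C/C[C@H](O)/C=C/[C@H]1C` | target

**Step count and risks**

Total step count: 25. Longest linear sequence: 14 steps (steps 12–20, then 21–25).

Steps most likely to fail:

1. Step 24 (proposed new method). What may go wrong: at 2 mM the ring-closing alkylation of the alkenylcopper may be slow. Hydride reduction or fluoride displacement of the triflate, protonation of the alkenylcopper, intermolecular alkylation to oligomers, or hydride delivery to the trienyl ester could then compete. Fallback (known chemistry): form C13–C14 by the intermolecular hydroalkylation and close the ring at the ester. It sets out from 9 and 25 and comes back at 32. Buffered HF·pyridine removes the primary TBS group of 9 to give tert-butyl (3S,5S,6E,11R)-3,5,11-tris(TBS-oxy)-13-hydroxy-9-methylidenetridec-6-enoate F1. Tf2O/2,6-lutidine converts it into the primary triflate tert-butyl (3S,5S,6E,11R)-3,5,11-tris(TBS-oxy)-9-methylidene-13-[(trifluoromethanesulfonyl)oxy]tridec-6-enoate F2. F2 and alkyne 25 are joined under the intermolecular conditions ((SIPr)CuOTf cat., (Me2HSi)2O, CsF, 1,4-dioxane, 45 °C, normal concentration) to the open-chain tert-butyl (3S,5S,6E,11S,14E,17S,18E,20R,21S,22E,24Z,26Z)-3,5,11,17-tetrakis(TBS-oxy)-20,24-dimethyl-9-methylidene-21-(TES-oxy)triaconta-6,14,18,22,24,26,29-heptaenoate F3. Buffered HF·pyridine removes the TES group to give the 21-hydroxy ester F4. TMSOTf/2,6-lutidine followed by K2CO3/MeOH work-up gives the 21-hydroxy seco acid F5. Yamaguchi macrolactonisation under high dilution then gives 32.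

2. Step 7. What may go wrong: poor branched-to-linear regioselectivity in the ruthenacycle formation, or alkene migration of the skipped diene on the metal. Fallback: build the 1,4-diene by an allyl–alkenyl Stille coupling. It sets out from 5 and 8 and comes back at 9. Palladium-catalysed linear allylic C–H acetoxylation of 5 (Pd(OAc)2, benzoquinone, DMSO/AcOH, 40 °C) gives tert-butyl (3S,5S,6E)-8-acetoxy-3,5-bis(TBS-oxy)oct-6-enoate F6. Molybdenum-catalysed Markovnikov hydrostannation of 8 (Mo(CO)3(CNtBu)3, Bu3SnH, THF, 55 °C) gives tributyl[(4S)-4,6-bis(TBS-oxy)hex-1-en-2-yl]stannane F7. Coupling of F6 with F7 (Pd2(dba)3, LiCl, DMF) at the unhindered allyl terminus gives 9.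

3. Step 21. What may go wrong: slow acylation of the hindered trienyl carbinol, allowing β-elimination of the activated β-silyloxy acid or ionisation and allylic transposition of the alcohol. Fallback: esterify early with the simple alcohol and build the alcohol half on the ester. It sets out from 11 and 20 and comes back at 28. Yamaguchi esterification of 20 with 11 gives (1E,3R,4R)-4-methyl-1-(tributylstannyl)hexa-1,5-dien-3-yl (3S,5S,6E,11R)-3,5,11,13-tetrakis(TBS-oxy)-9-methylidenetridec-6-enoate F8. Cross-metathesis with crotonaldehyde as in step 16 gives the enal ester F9. Stille coupling with 16 as in step 17 gives the pentaenal ester F10. Propargylation as in step 18 gives the C17 alcohol F11. Silylation (TBSCl, imidazole) then gives 28.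

Further compounds
F1 | step 24 | tert-butyl (3S,5S,6E,11R)-3,5,11-tris(TBS-oxy)-13-hydroxy-9-methylidenetridec-6-enoate | `CC(C)(C)OC(=O)C[C@@H](O[Si](C)(C)C(C)(C)C)C[C@H](O[Si](C)(C)C(C)(C)C)/C=C/CC(=C)C[C@@H](O[Si](C)(C)C(C)(C)C)CCO`
F2 | step 24 | tert-butyl (3S,5S,6E,11R)-3,5,11-tris(TBS-oxy)-9-methylidene-13-[(trifluoromethanesulfonyl)oxy]tridec-6-enoate | `CC(C)(C)OC(=O)C[C@@H](O[Si](C)(C)C(C)(C)C)C[C@H](O[Si](C)(C)C(C)(C)C)/C=C/CC(=C)C[C@@H](O[Si](C)(C)C(C)(C)C)CCOS(=O)(=O)C(F)(F)F`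
F3 | step 24 | tert-butyl (3S,5S,6E,11S,14E,17S,18E,20R,21S,22E,24Z,26Z)-3,5,11,17-tetrakis(TBS-oxy)-20,24-dimethyl-9-methylidene-21-(TES-oxy)triaconta-6,14,18,22,24,26,29-heptaenoate | `CC(C)(C)OC(=O)C[C@@H](O[Si](C)(C)C(C)(C)C)C[C@H](O[Si](C)(C)C(C)(C)C)/C=C/CC(=C)C[C@@H](O[Si](C)(C)C(C)(C)C)CC/C=C/C[C@H](O[Si](C)(C)C(C)(C)C)/C=C/[C@@H](C)[C@@H](O[Si](CC)(CC)CC)/C=C/C(C)=C\C=C/CC=C`
F4 | step 24 | tert-butyl (3S,5S,6E,11S,14E,17S,18E,20R,21S,22E,24Z,26Z)-3,5,11,17-tetrakis(TBS-oxy)-21-hydroxy-20,24-dimethyl-9-methylidenetriaconta-6,14,18,22,24,26,29-heptaenoate | `CC(C)(C)OC(=O)C[C@@H](O[Si](C)(C)C(C)(C)C)C[C@H](O[Si](C)(C)C(C)(C)C)/C=C/CC(=C)C[C@@H](O[Si](C)(C)C(C)(C)C)CC/C=C/C[C@H](O[Si](C)(C)C(C)(C)C)/C=C/[C@@H](C)[C@@H](O)/C=C/C(C)=C\C=C/CC=C`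
F5 | step 24 | (3S,5S,6E,11S,14E,17S,18E,20R,21S,22E,24Z,26Z)-3,5,11,17-tetrakis(TBS-oxy)-21-hydroxy-20,24-dimethyl-9-methylidenetriaconta-6,14,18,22,24,26,29-heptaenoic acid | `OC(=O)C[C@@H](O[Si](C)(C)C(C)(C)C)C[C@H](O[Si](C)(C)C(C)(C)C)/C=C/CC(=C)C[C@@H](O[Si](C)(C)C(C)(C)C)CC/C=C/C[C@H](O[Si](C)(C)C(C)(C)C)/C=C/[C@@H](C)[C@@H](O)/C=C/C(C)=C\C=C/CC=C`
F6 | step 7 | tert-butyl (3S,5S,6E)-8-acetoxy-3,5-bis(TBS-oxy)oct-6-enoate | `CC(C)(C)OC(=O)C[C@@H](O[Si](C)(C)C(C)(C)C)C[C@H](O[Si](C)(C)C(C)(C)C)/C=C/COC(C)=O`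
F7 | step 7 | tributyl[(4S)-4,6-bis(TBS-oxy)hex-1-en-2-yl]stannane | `C=C([Sn](CCCC)(CCCC)CCCC)C[C@@H](O[Si](C)(C)C(C)(C)C)CCO[Si](C)(C)C(C)(C)C`
F8 | step 21 | (1E,3R,4R)-4-methyl-1-(tributylstannyl)hexa-1,5-dien-3-yl (3S,5S,6E,11R)-3,5,11,13-tetrakis(TBS-oxy)-9-methylidenetridec-6-enoate | `C=C[C@@H](C)[C@@H](OC(=O)C[C@@H](O[Si](C)(C)C(C)(C)C)C[C@H](O[Si](C)(C)C(C)(C)C)/C=C/CC(=C)C[C@@H](O[Si](C)(C)C(C)(C)C)CCO[Si](C)(C)C(C)(C)C)/C=C/[Sn](CCCC)(CCCC)CCCC`
F9 | step 21 | (2E,4R,5R,6E)-4-methyl-1-oxo-7-(tributylstannyl)hepta-2,6-dien-5-yl (3S,5S,6E,11R)-3,5,11,13-tetrakis(TBS-oxy)-9-methylidenetridec-6-enoate | `O=C/C=C/[C@@H](C)[C@@H](OC(=O)C[C@@H](O[Si](C)(C)C(C)(C)C)C[C@H](O[Si](C)(C)C(C)(C)C)/C=C/CC(=C)C[C@@H](O[Si](C)(C)C(C)(C)C)CCO[Si](C)(C)C(C)(C)C)/C=C/[Sn](CCCC)(CCCC)CCCC`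
F10 | step 21 | (2E,4R,5S,6E,8Z,10Z)-4,8-dimethyl-1-oxotetradeca-2,6,8,10,13-pentaen-5-yl (3S,5S,6E,11R)-3,5,11,13-tetrakis(TBS-oxy)-9-methylidenetridec-6-enoate | `O=C/C=C/[C@@H](C)[C@@H](OC(=O)C[C@@H](O[Si](C)(C)C(C)(C)C)C[C@H](O[Si](C)(C)C(C)(C)C)/C=C/CC(=C)C[C@@H](O[Si](C)(C)C(C)(C)C)CCO[Si](C)(C)C(C)(C)C)/C=C/C(C)=C\C=C/CC=C`
F11 | step 21 | (4S,5E,7R,8S,9E,11Z,13Z)-4-hydroxy-7,11-dimethylheptadeca-5,9,11,13,16-pentaen-1-yn-8-yl (3S,5S,6E,11R)-3,5,11,13-tetrakis(TBS-oxy)-9-methylidenetridec-6-enoate | `C#CC[C@H](O)/C=C/[C@@H](C)[C@@H](OC(=O)C[C@@H](O[Si](C)(C)C(C)(C)C)C[C@H](O[Si](C)(C)C(C)(C)C)/C=C/CC(=C)C[C@@H](O[Si](C)(C)C(C)(C)C)CCO[Si](C)(C)C(C)(C)C)/C=C/C(C)=C\C=C/CC=C`
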